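The route rests on cutting the C5–C1 and C5–C6 bonds. Six atoms of the seven-membered ring (C1, C10, C9, C8, C7, C6; guaiane numbering) carry chain, methyl, H, oxygen, C11 and H just as a 5-substituted 4-methylsalicylate does, and C5, wedged between C1 and C6, also belongs to the cyclopentane. An enantioselective intramolecular Buchner reaction of a terminal diazoketone therefore closes the five-membered ring and expands the benzene ring to the cycloheptatriene in one operation while setting C5. The precursor is a 1-diazo-4-arylbutan-2-one whose phenol oxygen and cumyl alcohol oxygen are tied as a di-tert-butylsilylene; the p-coumarate is attached last.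

Key step: step 7

Assumption: the (S,S)-bis(oxazoline) ligand is taken to favour the arene face that leads to (5R)-14, and the mirror-image ligand is used if a first run shows the opposite sense; guaiane locants (C1–C15) serve only as atom numbers for the bicyclic compounds.

Step 1
Reactants: 1 methyl 2-hydroxy-4-methylbenzoate
Product: 2 methyl 5-bromo-2-hydroxy-4-methylbenzoate
Conditions: Br2 (1.05 equiv), CH2Cl2, 0 °C to rt
Reagents that add atoms: bromine, BrBr
Why: Electrophilic aromatic bromination is steered by the phenol to its para position, which is also ortho to the methyl group and meta to the ester, so a single regioisomer is expected.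

Step 2
Reactants: 2 methyl 5-bromo-2-hydroxy-4-methylbenzoate
Product: 4 4-bromo-2-(2-hydroxypropan-2-yl)-5-methylphenol, via aryl methyl ketone 3 (not isolated)
Conditions: MeMgBr (4 equiv), THF, 0 °C to rt; then water and pH 7 buffer at 0 °C
Reagents that add atoms: methylmagnesium bromide, C[Mg]Br
Why: Double Grignard addition to the ester (after deprotonation of the phenol, through ketone 3) gives the tertiary cumyl alcohol that supplies C12 and C13, and the aryl bromide does not exchange with MeMgBr at these temperatures.

Step 3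
Reactants: 4 4-bromo-2-(2-hydroxypropan-2-yl)-5-methylphenol
Product: 5 6-bromo-2,2-di-tert-butyl-4,4,7-trimethyl-4H-1,3,2-benzodioxasiline
Conditions: t-Bu2Si(OTf)2 (1.1 equiv), 2,6-lutidine (3 equiv), CH2Cl2, 0 °C to rt
Reagents that add atoms: di-tert-butylsilyl bis(trifluoromethanesulfonate), CC(C)(C)[Si](OS(=O)(=O)C(F)(F)F)(OS(=O)(=O)C(F)(F)F)C(C)(C)C
Why: Silylene formation with the silyl bis-triflate bridges the phenol and the tertiary benzylic hydroxyl in a six-membered ring, and the lutidine buffer keeps the acid-sensitive cumyl alcohol from ionizing.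

Step 4
Reactants: 5 6-bromo-2,2-di-tert-butyl-4,4,7-trimethyl-4H-1,3,2-benzodioxasiline; 6 benzyl acrylate
Product: 7 benzyl (E)-3-(2,2-di-tert-butyl-4,4,7-trimethyl-4H-1,3,2-benzodioxasilin-6-yl)acrylate
Conditions: Pd2(dba)3 (1.5 mol %), [HP(t-Bu)3]BF4 (6 mol %), Cy2NMe (1.2 equiv), dioxane, 60 °C
Reagents that add atoms: none
Why: Mizoroki–Heck reaction, in which zerovalent palladium carrying the bulky electron-rich phosphine inserts into the hindered, electron-rich C–Br bond and syn carbopalladation followed by syn β-hydride elimination gives the E-cinnamate.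

Step 5
Reactants: 7 benzyl (E)-3-(2,2-di-tert-butyl-4,4,7-trimethyl-4H-1,3,2-benzodioxasilin-6-yl)acrylate
Product: 9 3-(2,2-di-tert-butyl-4,4,7-trimethyl-4H-1,3,2-benzodioxasilin-6-yl)propanoic acid, via saturated benzyl ester 8 (not isolated)
Conditions: H2 (1 atm), palladium on carbon (10% Pd/C), EtOAc, rt
Reagents that add atoms: none
Why: Heterogeneous catalytic hydrogenation saturates the conjugated alkene and hydrogenolysis then removes the benzyl group, while the aryl and tertiary silyl ether linkages are stable in neutral ethyl acetate.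

Step 6
Reactants: 9 3-(2,2-di-tert-butyl-4,4,7-trimethyl-4H-1,3,2-benzodioxasilin-6-yl)propanoic acid; 10 trimethylsilyldiazomethane
Product: 12 1-diazo-4-(2,2-di-tert-butyl-4,4,7-trimethyl-4H-1,3,2-benzodioxasilin-6-yl)butan-2-one, via mixed carbonic anhydride 11 (not isolated)
Conditions: i-BuOCOCl (1.1 equiv), Et3N (1.2 equiv), THF, −15 °C; then 10 (2 equiv, hexanes), MeCN/THF, 0 °C to rt
Reagents that add atoms: none
Why: C-acylation of the diazoalkane by the mixed carbonic anhydride (diazoketone synthesis of the Arndt–Eistert type), with transfer of the silyl group to the departing carbonate, gives the terminal diazoketone without any HCl that could open the cumyl silyl ether.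

Step 7
Reactants: 12 1-diazo-4-(2,2-di-tert-butyl-4,4,7-trimethyl-4H-1,3,2-benzodioxasilin-6-yl)butan-2-one
Product: 14 (5R)-8,11-(di-tert-butylsilanediyldioxy)-15-norguaia-1(10),6,8-trien-4-one, via norcaradiene 13 (not isolated)
Conditions: CuCl (5 mol %), Na[B(3,5-(CF3)2C6H3)4] (6 mol %), 2,2'-(propane-2,2-diyl)bis[(4S)-4-phenyl-4,5-dihydro-1,3-oxazole] (6 mol %), CH2Cl2, reflux, slow addition of 12; rapid filtration through neutral alumina, used at once
Reagents that add atoms: none
Why: Loss of N2 from 12 at the cationic monovalent copper centre gives an electrophilic carbene that the three-atom tether holds over the ipso carbon, so it adds across the C1–C6 π bond to give norcaradiene 13, whose C1–C6 σ bond then opens by a disrotatory six-electron electrocyclic reaction to cycloheptatriene 14. The closest known reaction type is the catalytic enantioselective intramolecular Buchner reaction of 1-diazo-4-arylbutan-2-ones to 3,4-dihydroazulen-1(2H)-ones under copper bis(oxazoline) or chiral dirhodium carboxylate catalysis. The cyclopentanone closes by intramolecular [2+1] cycloaddition (bond C5–C1 completes the five-membered ring, bond C5–C6 the cyclopropane), and the seven-membered ring is not cyclized but arises by ring expansion when the shared C1–C6 bond of the norcaradiene breaks. C5 is the only stereocentre formed and is controlled by the chiral bis(oxazoline) ligand, which decides the arene face to which the carbene adds. The step needs attack at the C1–C6 bond and not at C1–C10, which the C10 methyl group secures by making the latter bond fully substituted, and it needs cyclopropanation to win over ipso attack or aromatic substitution, which the neutral medium and the robust dialkoxysilane on the para oxygen favour. The triene of 14 falls at C1=C10, C8=C9 (a silyl enol ether that masks the C8 ketone) and C6=C7 (the handle for C7), and because 14 is acid-labile and its C5–H is acidic it is carried straight into step 8.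

Step 8
Reactants: 14 (5R)-8,11-(di-tert-butylsilanediyldioxy)-15-norguaia-1(10),6,8-trien-4-one
Product: 15 (5S)-8,11-(di-tert-butylsilanediyldioxy)guaia-1(10),4(15),6,8-tetraene
Conditions: Cp2Ti(μ-CH2)(μ-Cl)AlMe2 (1.3 equiv, toluene), pyridine, THF, −40 to 0 °C
Reagents that add atoms: Cp2Ti(μ-CH2)(μ-Cl)AlMe2, C[Al-]1(C)C[Ti]([Cl+]1)(C2C=CC=C2)C3C=CC=C3
Why: Carbonyl methylenation by the titanium methylidene ([2+2] cycloaddition and cycloreversion through an oxatitanacyclobutane) is not basic, so the acidic C5–H next to the ketone is not epimerized and the silyl enol ether is untouched.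

Step 9
Reactants: 15 (5S)-8,11-(di-tert-butylsilanediyldioxy)guaia-1(10),4(15),6,8-tetraene
Product: 16 (4S,5R)-8,11-(di-tert-butylsilanediyldioxy)guaia-1(10),6,8-triene
Conditions: 2-nitrobenzenesulfonylhydrazide (6 equiv, in portions), Et3N, CH2Cl2, rt
Reagents that add atoms: none
Why: Diimide reduction is a concerted syn transfer of H2 that discriminates strongly by substitution, so only the exocyclic 1,1-disubstituted alkene should react, and from the face of H5 because C6 and the folded seven-membered ring shield the other face, which places H4 cis to H5 and the C4 methyl cis to C6.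

Step 10
Reactants: 16 (4S,5R)-8,11-(di-tert-butylsilanediyldioxy)guaia-1(10),6,8-triene
Product: 18 (4S,5R)-11-hydroxyguaia-1(10),6-dien-8-one, via fluorosilyl ether 17 (not isolated)
Conditions: Bu4NF (2.5 equiv), AcOH (2.5 equiv), THF, 0 °C to rt
Reagents that add atoms: none
Why: Fluoride-induced desilylation opens the Si–O(enol) bond first, acetic acid protonates the cross-conjugated dienolate kinetically at its α-carbon C9 so that C1=C10 stays out of conjugation, and a second fluoride then releases the tertiary C11 alcohol from fluorosilyl ether 17.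

Step 11
Reactants: 18 (4S,5R)-11-hydroxyguaia-1(10),6-dien-8-one
Product: 19 (4S,5R,8S)-guaia-1(10),6-diene-8,11-diol
Conditions: (R)-2-methyl-CBS-oxazaborolidine (0.2 equiv), catecholborane (2 equiv), toluene, −78 °C; then water, pH 7 buffer
Reagents that add atoms: none
Why: Corey–Bakshi–Shibata reduction, in which the oxazaborolidine binds the ketone oxygen anti to the larger C7 alkenyl flank (which carries C11) and delivers hydride 1,2 from one face, so the (R)-catalyst should give the (8S)-alcohol under reagent control, while catecholborane at −78 °C spares the free tertiary hydroxyl and the alkenes.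

Step 12
Reactants: 19 (4S,5R,8S)-guaia-1(10),6-diene-8,11-diol
Product: 20 (4S,5S,7S,8S)-guai-1(10)-ene-8,11-diol
Conditions: [Ir(cod)(PCy3)(py)]PF6 (5 mol %), H2 (1 atm), CH2Cl2, 0 °C to rt
Reagents that add atoms: none
Why: Hydroxyl-directed homogeneous hydrogenation, in which the cationic iridium centre is anchored by the C8 hydroxyl and adds H2 to C6=C7 from the face of that hydroxyl, which is also the face of H5, so H7 ends cis to the C8 oxygen (C11 trans to it), while the tetrasubstituted C1=C10 alkene reacts far more slowly.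

Step 13
Reactants: 21 (E)-3-(4-hydroxyphenyl)acrylic acid
Product: 23 (E)-3-[4-(tert-butyldimethylsilyloxy)phenyl]acrylic acid, via bis-silyl coumarate 22 (not isolated)
Conditions: TBSCl (2.3 equiv), imidazole (5 equiv), DMF, rt; then AcOH/THF/H2O (3:1:1), rt
Reagents that add atoms: tert-butyldimethylsilyl chloride, CC(C)(C)[Si](C)(C)Cl
Why: Silylation of both acidic hydroxyls followed by chemoselective hydrolysis of the much more labile silyl ester leaves the phenol protected and the E-alkene untouched.

Step 14
Reactants: 20 (4S,5S,7S,8S)-guai-1(10)-ene-8,11-diol; 23 (E)-3-[4-(tert-butyldimethylsilyloxy)phenyl]acrylic acid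
Product: 24 (4S,5S,7S,8S)-11-hydroxyguai-1(10)-en-8-yl (E)-3-[4-(tert-butyldimethylsilyloxy)phenyl]acrylate
Conditions: DCC (1.5 equiv), DMAP (0.3 equiv), CH2Cl2, 0 °C to rt
Reagents that add atoms: none
Why: Steglich esterification, in which the O-acylisourea is relayed by DMAP as an acylpyridinium ion that acylates the secondary C8 hydroxyl with retention, while the tertiary C11 hydroxyl is too hindered to compete.

Step 15
Reactants: 24 (4S,5S,7S,8S)-11-hydroxyguai-1(10)-en-8-yl (E)-3-[4-(tert-butyldimethylsilyloxy)phenyl]acrylate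
Product: 25 (4S,5S,7S,8S)-11-hydroxyguai-1(10)-en-8-yl (E)-3-(4-hydroxyphenyl)acrylate
Conditions: Bu4NF (1.2 equiv), AcOH (1.2 equiv), THF, 0 °C
Reagents that add atoms: none
Why: Fluoride-induced cleavage of the aryl silyl ether is fast at 0 °C, and the acetic acid buffer keeps the liberated phenoxide from attacking the cinnamate ester.

Compound list

1 | methyl 2-hydroxy-4-methylbenzoate (methyl 4-methylsalicylate) | COC(=O)c1ccc(C)cc1O | starting material
2 | methyl 5-bromo-2-hydroxy-4-methylbenzoate | COC(=O)c1cc(Br)c(C)cc1O | intermediate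
3 | 1-(5-bromo-2-hydroxy-4-methylphenyl)ethan-1-one (present as its bromomagnesium phenoxide) | CC(=O)c1cc(Br)c(C)cc1O | intermediate (not isolated)
4 | 4-bromo-2-(2-hydroxypropan-2-yl)-5-methylphenol | CC(C)(O)c1cc(Br)c(C)cc1O | intermediate
5 | 6-bromo-2,2-di-tert-butyl-4,4,7-trimethyl-4H-1,3,2-benzodioxasiline | CC1(C)O[Si](C(C)(C)C)(C(C)(C)C)Oc2cc(C)c(Br)cc21 | intermediate
6 | benzyl acrylate | C=CC(=O)OCc1ccccc1 | starting material
7 | benzyl (E)-3-(2,2-di-tert-butyl-4,4,7-trimethyl-4H-1,3,2-benzodioxasilin-6-yl)acrylate | CC1(C)O[Si](C(C)(C)C)(C(C)(C)C)Oc2cc(C)c(/C=C/C(=O)OCc3ccccc3)cc21 | intermediate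
8 | benzyl 3-(2,2-di-tert-butyl-4,4,7-trimethyl-4H-1,3,2-benzodioxasilin-6-yl)propanoate | CC1(C)O[Si](C(C)(C)C)(C(C)(C)C)Oc2cc(C)c(CCC(=O)OCc3ccccc3)cc21 | intermediate (not isolated)
9 | 3-(2,2-di-tert-butyl-4,4,7-trimethyl-4H-1,3,2-benzodioxasilin-6-yl)propanoic acid | CC1(C)O[Si](C(C)(C)C)(C(C)(C)C)Oc2cc(C)c(CCC(=O)O)cc21 | intermediate
10 | trimethylsilyldiazomethane | C[Si](C)(C)C=[N+]=[N-] | starting material
11 | isobutyl carbonic anhydride of acid 9 | CC1(C)O[Si](C(C)(C)C)(C(C)(C)C)Oc2cc(C)c(CCC(=O)OC(=O)OCC(C)C)cc21 | intermediate (not isolated)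
12 | 1-diazo-4-(2,2-di-tert-butyl-4,4,7-trimethyl-4H-1,3,2-benzodioxasilin-6-yl)butan-2-one | CC1(C)O[Si](C(C)(C)C)(C(C)(C)C)Oc2cc(C)c(CCC(=O)C=[N+]=[N-])cc21 | intermediate
13 | norcaradiene valence isomer of 14: cyclopropane C1–C5–C6 cis-fused to the cyclopentanone and to the cyclohexadiene (C7=C8, C9=C10), H5 over the six-membered ring, C5 configured as in 14 | CC1=CC2=C(C(C)(C)O[Si](C(C)(C)C)(C(C)(C)C)O2)[C@@H]3[C@H]4C(=O)CC[C@@]134 | intermediate (not isolated)
14 | (5R)-8,11-(di-tert-butylsilanediyldioxy)-15-norguaia-1(10),6,8-trien-4-one (dihydroazulenone; O8 and O11 bridged by Si(t-Bu)2) | CC1=C2CCC(=O)[C@@H]2C=C3C(=C1)O[Si](C(C)(C)C)(C(C)(C)C)OC3(C)C | intermediate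
15 | (5S)-8,11-(di-tert-butylsilanediyldioxy)guaia-1(10),4(15),6,8-tetraene (4-methylene compound) | CC1=C2CCC(=C)[C@@H]2C=C3C(=C1)O[Si](C(C)(C)C)(C(C)(C)C)OC3(C)C | intermediate
16 | (4S,5R)-8,11-(di-tert-butylsilanediyldioxy)guaia-1(10),6,8-triene (H4 cis to H5) | CC1=C2CC[C@H](C)[C@@H]2C=C3C(=C1)O[Si](C(C)(C)C)(C(C)(C)C)OC3(C)C | intermediate
17 | (4S,5R)-11-(di-tert-butylfluorosilyloxy)guaia-1(10),6-dien-8-one | CC1=C2CC[C@H](C)[C@@H]2C=C(C(C)(C)O[Si](F)(C(C)(C)C)C(C)(C)C)C(=O)C1 | intermediate (not isolated)
18 | (4S,5R)-11-hydroxyguaia-1(10),6-dien-8-one | CC1=C2CC[C@H](C)[C@@H]2C=C(C(C)(C)O)C(=O)C1 | intermediate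
19 | (4S,5R,8S)-guaia-1(10),6-diene-8,11-diol (8-OH cis to H5) | CC1=C2CC[C@H](C)[C@@H]2C=C(C(C)(C)O)[C@@H](O)C1 | intermediate
20 | (4S,5S,7S,8S)-guai-1(10)-ene-8,11-diol (H7 cis to 8-OH and to H5) | CC1=C2CC[C@H](C)[C@@H]2C[C@H](C(C)(C)O)[C@@H](O)C1 | intermediate
21 | (E)-3-(4-hydroxyphenyl)acrylic acid (p-coumaric acid) | OC(=O)/C=C/c1ccc(O)cc1 | starting material
22 | tert-butyldimethylsilyl (E)-3-[4-(tert-butyldimethylsilyloxy)phenyl]acrylate | CC(C)(C)[Si](C)(C)OC(=O)/C=C/c1ccc(O[Si](C)(C)C(C)(C)C)cc1 | intermediate (not isolated)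
23 | (E)-3-[4-(tert-butyldimethylsilyloxy)phenyl]acrylic acid | OC(=O)/C=C/c1ccc(O[Si](C)(C)C(C)(C)C)cc1 | intermediate
24 | (4S,5S,7S,8S)-11-hydroxyguai-1(10)-en-8-yl (E)-3-[4-(tert-butyldimethylsilyloxy)phenyl]acrylate | CC1=C2CC[C@H](C)[C@@H]2C[C@H](C(C)(C)O)[C@@H](OC(=O)/C=C/c2ccc(O[Si](C)(C)C(C)(C)C)cc2)C1 | intermediate
25 | (4S,5S,7S,8S)-11-hydroxyguai-1(10)-en-8-yl (E)-3-(4-hydroxyphenyl)acrylate (CNP0403230.1) | CC1=C2CC[C@H](C)[C@@H]2C[C@H](C(C)(C)O)[C@@H](OC(=O)/C=C/c2ccc(O)cc2)C1 | target

Total step count: 15.
Longest linear sequence: 14 steps (steps 1 to 12, 14 and 15, from 1 to 25); step 13 is the one-step side branch.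

Steps most likely to fail

Step 7. The catalyst may discriminate poorly between the two arene faces with a terminal diazoketone. The carbene may also attack the ipso carbon with loss of silicon from the para oxygen, or traces of acid may rearrange the cycloheptatriene into a 2-tetralone. The fallback sets out from 12 and gives up catalyst control of C5 in favour of a resolution. Rh2(OAc)4 (1 mol %) in CH2Cl2 at room temperature, the best-established neutral catalyst for this substrate class, should convert 12 into the racemic azulenone F1. Preparative chromatography on a chiral stationary phase (cellulose tris(3,5-dimethylphenylcarbamate), heptane/2-propanol) then separates the enantiomers; it sets aside the (5S)-enantiomer F2 and comes back to the route at 14, which goes on into step 8.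

Step 9. Diimide is small, so the two faces of the exocyclic alkene may be told apart poorly, and the large excess needed for a 1,1-disubstituted alkene may begin to reduce the triene. The fallback sets out from 15 and replaces the small reagent by a bulky borane followed by deoxygenation. 9-Borabicyclo[3.3.1]nonane (THF, 0 °C to rt) should add to the methylene group from the face of H5 to give the B-alkyl-9-borabicyclononane F3. Oxidation with NaBO3·4H2O in THF/water gives the primary C15 alcohol F4, and TsCl with pyridine and DMAP gives the tosylate F5. Displacement with LiEt3BH in THF at 0 °C turns C15 into the methyl group and comes back to the route at 16.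

Step 10. Loss of the hindered fluorosilyl group from the tertiary oxygen may be slow. The β,γ-unsaturated ketone would then stay exposed to fluoride and acetate, which invites migration of C1=C10 into conjugation with the C8 carbonyl or vinylogous enolization at C5. The fallback sets out from 16 and moves the second desilylation behind the reduction. One equivalent of Bu4NF and AcOH in THF at −40 °C should stop at fluorosilyl ether 17, which is isolated here. Reduction of 17 under the conditions of step 11 gives the fluorosilyl-protected (8S)-allylic alcohol F6, now free of the sensitive ketone. HF·pyridine in THF/pyridine then removes the silyl group and comes back to the route at 19.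

Further compounds

F1 | step 7 | racemic 8,11-(di-tert-butylsilanediyldioxy)-15-norguaia-1(10),6,8-trien-4-one | CC1=C2CCC(=O)C2C=C3C(=C1)O[Si](C(C)(C)C)(C(C)(C)C)OC3(C)C
F2 | step 7 | (5S)-enantiomer of 14 | CC1=C2CCC(=O)[C@H]2C=C3C(=C1)O[Si](C(C)(C)C)(C(C)(C)C)OC3(C)C
F3 | step 9 | B-alkyl-9-borabicyclo[3.3.1]nonane from 15 (boron on C15, H4 cis to H5) | CC1=C2CC[C@H](CB3C4CCCC3CCC4)[C@@H]2C=C3C(=C1)O[Si](C(C)(C)C)(C(C)(C)C)OC3(C)C
F4 | step 9 | 15-hydroxy derivative of 16 | CC1=C2CC[C@H](CO)[C@@H]2C=C3C(=C1)O[Si](C(C)(C)C)(C(C)(C)C)OC3(C)C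
F5 | step 9 | 15-(p-toluenesulfonyloxy) derivative of 16 | CC1=C2CC[C@H](COS(=O)(=O)c3ccc(C)cc3)[C@@H]2C=C3C(=C1)O[Si](C(C)(C)C)(C(C)(C)C)OC3(C)C
F6 | step 10 | (4S,5R,8S)-11-(di-tert-butylfluorosilyloxy)guaia-1(10),6-dien-8-ol | CC1=C2CC[C@H](C)[C@@H]2C=C(C(C)(C)O[Si](F)(C(C)(C)C)C(C)(C)C)[C@@H](O)C1
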